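Take temperature first: ochre, amber, grey and violet are charged alike and stand at 10 °C, 25 °C, 40 °C and 55 °C.

the same everywhere: racemization catalyst 0.28 mM

| run | left-handed substrate | right-handed substrate | reagent | free catalyst | impurity | temperature | remark | time |
|---|---|---|---|---|---|---|---|---|
| alpha | 20 mM | 20 mM | 44 mM | 1 mM | 0.19 mM | 21 °C | run made earlier |  |
| zeta | 20 mM | 20 mM | 44 mM | 1 mM | 0.76 mM | 46 °C | run made earlier |  |
| epsilon | 30 mM | 30 mM | 44 mM | 1 mM | 0.38 mM | 21 °C | run made earlier |  |
| ochre | 20 mM | 20 mM | 44.0 mM | 1.0 mM | 0.38 mM | 10 °C |  | 40 h |
| violet | 20 mM | 20 mM | 44.0 mM | 1.0 mM | 0.38 mM | 55 °C |  | 40 h |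
| amber | 20 mM | 20 mM | 44.0 mM | 1.0 mM | 0.38 mM | 25 °C |  | 40 h |
| grey | 20 mM | 20 mM | 44.0 mM | 1.0 mM | 0.38 mM | 40 °C |  | 40 h |

- alpha (time / h: left-handed product / %, left-handed substrate / %): 1.33: 14.9, 34.9; 4.00: 29.6, 23.1; 8.00: 39.6, 16.7; 12.0: 44.1, 14.7; 15.0: 46.8, 13.1; 20.0: 49.8, 11.9
- zeta (time / h: left-handed product / %, left-handed substrate / %): 0.417: 5.0, 45.2; 0.667: 6.3, 43.5; 1.33: 8.3, 42.9; 2.00: 9.0, 42.4; 3.00: 9.2, 43.2; 5.00: 9.5, 43.5
- epsilon (time / h: left-handed product / %, left-handed substrate / %): 4.00: 24.0, 28.2; 8.00: 32.1, 22.9; 12.0: 36.5, 21.2; 15.0: 38.3, 20.5; 20.0: 41.1, 19.5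

(standard deviation of a reading: 0.3 percentage points)

- the flask with the highest amount of left-handed product, in percent of the left-handed substrate and right-handed substrate together charged ("all alike" if they lie within 1.5 percentage points) (ochre / violet / amber / grey / all alike)
- final left-handed product, as a percentage of the left-handed substrate and right-handed substrate together charged, in ochre
- final left-handed product, as a percentage of the left-handed substrate and right-handed substrate together charged, in violet
- final left-handed product, as a percentage of the left-handed substrate and right-handed substrate together charged, in amber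
- final left-handed product, as a percentage of the left-handed substrate and right-handed substrate together charged, in grey

- free catalyst is single-handed; left-handed substrate and right-handed substrate are mirror images of each other, charged as a racemate, each of them at the stated concentration
- the numbers in the tables scatter with a standard deviation of 0.3 percentage points

Look at zeta, the simulated run nearest to violet, at 46 °C. Its left-handed product crept from 9.2% to 9.5% between 3.00 h and 5.00 h, while left-handed substrate stood at 43.5%, more than the product. Substrate is present and turnover has nearly stopped, so suspect the catalyst. Alpha, at 21 °C, was still gaining at 20.0 h.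

Define the reach as the hourly fraction of left-handed substrate that the free catalyst turns at the start, times the catalyst's life in hours. Leaving racemization aside and treating the loss as pseudo-first-order, the final product share is 0.5 × (1 − exp(−reach)). Turned around, this formula gives an exponent from a reading that lies below its ceiling of 0.5 of the charge.

Solve the hot end. Zeta's last reading gives 0.211. Assume that impurity removes catalyst mole for mole, which leaves 24.0% of zeta's catalyst working, so a full charge would reach 0.878. Check this at 4.00 h: the exponent is 0.896 in alpha and 0.654 in epsilon, a ratio of 0.730, while the surviving catalyst shares give 0.765.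

Solve the cold end. Alpha's exponent grows from 0.896 to 1.57 by 8.00 h, so its second block delivers 0.752 of the first. If the catalyst dies by a steady fraction, each later block repeats that ratio, and the blocks sum to 3.61. A full charge would therefore reach 4.45.

Join the ends by drawing the logarithm of the reach as a straight line in temperature, and extend it to 55 °C. With 62.0% of the catalyst surviving, violet's reach is 0.303, so I expect 13.1% of left-handed product.

The forecast, reading a “selective catalyst that dies over time”, names ochre as highest. It gives ochre 50% (42% to 57%), amber 43% (38% to 49%), grey 26% (20% to 33%) and violet 14% (9% to 21%), the last a little above my figure.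

    reagent + free catalyst + left-handed substrate → free catalyst + left-handed product (k = 180 M⁻² min⁻¹, Ea = 39.0 kJ mol⁻¹)
    reagent + free catalyst + right-handed substrate → free catalyst + right-handed product (k = 56.0 M⁻² min⁻¹, Ea = 43.0 kJ mol⁻¹)
    left-handed substrate + racemization catalyst ⇌ right-handed substrate + racemization catalyst, rate k3*[racemization catalyst]*[left-handed substrate] forward; the back reaction follows from the equilibrium constant (k = 5.10 M⁻¹ min⁻¹, Ea = 42.0 kJ mol⁻¹)
    free catalyst → spent catalyst A (k = 0.00160 min⁻¹, Ea = 103 kJ mol⁻¹)
    free catalyst + impurity → spent catalyst B (k = 5800 M⁻¹ min⁻¹, Ea = 42.0 kJ mol⁻¹)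
    (constants at 25 °C)

The flasks end at ochre 51.7%, amber 47.6%, grey 26.6% and violet 11.8%, so ochre holds the most. In violet at 0.139 h, the half-life of free catalyst on the way to spent catalyst A is 0.16 h, far shorter than the 40 h of standing, and the product stands at 11.8% after 400 h. Reversed, violet's result is a reach of 0.269, beside my 0.303. For a repeat of violet at 30 °C, the same line gives a reach of 1.54, hence 39.3%, and that flask holds 40.7%.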